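## Structural features

The target is a meta-terphenyl built from three phloroglucinol rings; it has no stereocentre and its two biaryl axes carry no configurational descriptor, so nothing stereochemical has to be set. Ring B carries ring A and ring C on the two carbons that flank its 2'-hydroxyl, and each outer ring is attached through the carbon lying between two of its own oxygens, so both biaryl bonds have four ortho oxygens. Seven of the nine oxygens are free phenols and two are aryl hydrogen sulfates, one on an ortho oxygen of each outer ring. The aryl sulfate monoesters are the fragile groups: they hydrolyse in acid but tolerate base and hydrogenolysis, so they are introduced late and kept as salts. The polyphenol itself is very electron-rich and is open to air oxidation, to attack of carbon electrophiles at its ring CH positions and to acid-induced dibenzofuran formation between neighbouring hydroxyls. The carbon skeleton is easy; the real difficulty is to sulfate two of nine similar oxygens, stopping at one of the two equivalent ortho oxygens of each outer ring and sparing the ring B hydroxyl. The key step exploits the fact that the 2'-oxygen of ring B can share one boron atom with one ortho oxygen of ring A and one of ring C (two fused seven-membered rings), which turns the second ortho oxygen of each outer ring toward the benzyloxy side of ring B and leaves only these two hydroxyls free.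

## Logic of the disconnections

13 ⇒ 12. The four O–CH2Ph bonds of the spectator ethers are cut last. Hydrogenolysis is the one deprotection that an aryl sulfate salt tolerates without acid, so benzyl is kept for the two para oxygens and for the two outer oxygens of ring B. The forward step must run near neutral pH so that no O–S bond is lost.

12 ⇒ 10 (through 11). The two aryl O–S bonds are cut. This removes all charge and leaves a pentaol whose five hydroxyls are the ring B hydroxyl and the four outer ortho hydroxyls. The forward step must react at only two of them, one per outer ring; the borate 11 is there to mask the other three.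

10 ⇒ 9. Five acetal O–CH2 bonds are cut. One temporary group on all five oxygens lets a single mild solvolysis expose the pentaol while the benzyl ethers stay. The 2-(trimethylsilyl)ethoxymethyl group is chosen over methoxymethyl because it directs metalation equally well, its chloride is far less volatile than the carcinogenic reagent that the methoxymethyl group requires, and it can also be removed by fluoride.

9 ⇒ 8 + 6. Both biaryl C–C bonds are cut in one two-fold Negishi disconnection. It divides the molecule into one ring B dibromide and two identical outer-ring nucleophiles, at the price of forming two tetra-ortho-oxygenated biaryl bonds. An arylzinc is preferred to a boronic acid because 2,6-dialkoxyarylboron compounds protodeboronate easily. A lead-mediated C–H arylation of 4 would make the same bonds without 5 and 6 but needs stoichiometric lead and a mercury catalyst; it is kept in reserve for reasons of safety.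

8 ⇒ 7 ⇒ 3. The C–Zn and C–Li bonds go back to the C–H bond between the two acetal oxygens of 3. Two flanking acetal groups make this the most readily lithiated position, so no halogenation of the outer ring is needed.

6 ⇒ 5 ⇒ 4. The acetal O–C bond and the two C–Br bonds are cut. The free hydroxyl of 4 is used to steer both bromines to its ortho positions; the demand is ortho selectivity over the equally activated para position.

3 ⇒ 2 ⇒ 1. Two acetal O–C bonds and one benzyl O–C bond are cut, leading to 1. The monobenzylation is statistical and is run with excess 1.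

## Other disconnections considered

Alternative 1: The cut is made inside each outer ring, at the two C–C bonds to the carbon that carries the oxygen to be sulfated and at the C–O bond of the para ester. In the forward sense the bis(enyne) A2, a ring B core bearing two 3-pivaloyloxy-1,4-enyne arms, would react under CO with [Rh(CO)2Cl]2 by 1,2-acyloxy migration and [5+1] cycloaddition to the terphenyl diol A1.
In favour: in A1 the oxygen to be sulfated is born as the only free hydroxyl of each outer ring, with the ring B oxygens benzylated and the para oxygen esterified. Sulfation of A1 would therefore be ordinary chemistry, and on this point the alternative is better than step 7.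
Against: A2 needs a long chain-building sequence on ring B (enol ether alkenes, propargylic pivalates). The ring closure has to take place at an alkene terminus carrying a di-ortho-substituted aryl group. Competing acyloxy shifts are conceivable. CO is a toxic gas. A pivalate cleavage is added after sulfation.
Comparison: both plans end with hydrogenolysis next to the sulfates, so they are equal there. The chosen plan makes the skeleton by cross-coupling in far fewer steps and keeps its one untested event for a late, easily diagnosed step, whereas here the untested event is the skeleton-forming cascade that turns A2 into A1.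

Alternative 2: Ring B is cut. The 4-aryl-3-(benzyloxy)cyclobutenone A4 and the aryl siloxyalkyne A5 would combine on heating (Danheiser benzannulation: vinylketene, [2+2], ring opening, six-electron closure) to the terphenyl A3, in which the ring B hydroxyl lies between the two aryl groups.
In favour: the position of the ring B hydroxyl of A3 follows from the mechanism, which is better than relying on the directed bromination of step 3. The outer rings of A4 and A5 carry a methoxymethyl group on the oxygen to be sulfated and a benzyl group on the other, so the sulfation sites are fixed by ordinary protecting groups.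
Against: A4 and A5 each need an outer ring with three differently substituted oxygens, which is harder to make than 3. Both reacting carbons carry di-ortho-substituted aryl groups. After the key step the ring B hydroxyl of A3 must be capped, the acetals removed, the sulfates installed and the silyl ether cleaved before hydrogenolysis.
Comparison: both routes deliver the ring B hydroxyl free, so they are equal on that structural point; the chosen plan uses it as the anchor of the template instead of masking it. The chosen plan is clearly ahead on step economy, the alternative on the certainty of the sulfation itself.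

Alternative 3: Both outer rings are cut. Two molecules of the cyclobutenone A7, 3-(benzyloxy)cyclobut-2-en-1-one, would react with the bis(siloxyalkyne) A8 of ring B in a two-directional Danheiser benzannulation to the terphenyl diol A6.
In favour: A7 is small and used twice. Each outer ring of A6 emerges with a free ortho hydroxyl (from the ketene carbon), a silylated ortho oxygen and a benzylated para oxygen, and ring B is fully benzylated, so the two hydroxyls to be sulfated are the only free ones. In certainty of site selection this is better than step 7 and equal to the protecting-group fallback given below.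
Against: A8 carries two ynol silyl ethers, each between two benzyloxy groups, and needs several steps from a ring B diester. The 3-alkoxy group should make A7 slower to open. Both arms of A8 must react. A fluoride step is added.
Comparison: three operations follow the key step (sulfation, desilylation, hydrogenolysis) against one in the chosen plan, and the overall count is higher. Mechanistically the benzannulation is established in type but not for such hindered partners, so the uncertainty sits in the skeleton-forming step.

Key step: step 7

Assumption 1: the two biaryl axes are taken as configurationally undefined, as in the target, and no atropisomer control is attempted.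
Assumption 2: 12 and 13 are drawn as neutral hydrogen sulfates like the target but are carried as sodium salts; the acid form is released only at the end on a cold acidic resin. 10 and 12 differ by two SO3 units, 12 and 13 by four benzyl groups.

## Route

Step 1
Reactants: 1 phloroglucinol (benzene-1,3,5-triol)
Product: 2 5-(benzyloxy)benzene-1,3-diol
Conditions: BnBr (1 equiv), 1 (3 equiv), K2CO3, DMF, 0 °C to rt
Reagents that add atoms: benzyl bromide, BrCc1ccccc1
Why: Williamson etherification in a polar aprotic solvent, where O-alkylation of the phenoxide should dominate over C-benzylation; the excess of 1 limits double benzylation and unreacted 1 is washed out with water, so a statistical but simple monoprotection is accepted.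

Step 2
Reactants: 2 5-(benzyloxy)benzene-1,3-diol
Product: 3 1-(benzyloxy)-3,5-bis{[2-(trimethylsilyl)ethoxy]methoxy}benzene
Conditions: SEMCl, i-Pr2NEt, CH2Cl2, 0 °C to rt
Reagents that add atoms: 2-(trimethylsilyl)ethoxymethyl chloride, C[Si](C)(C)CCOCCl
Why: O-alkylation of both phenols by the hard chloromethyl ether (acetal protection); the two acetal oxygens later direct metalation to the carbon between them.

Step 3
Reactants: 4 3,5-bis(benzyloxy)phenol
Product: 5 3,5-bis(benzyloxy)-2,6-dibromophenol
Conditions: NBS (2.0 equiv), i-Pr2NH (cat.), CH2Cl2, −78 to 0 °C, dark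
Reagents that add atoms: N-bromosuccinimide, O=C1CCC(=O)N1Br
Why: Amine-catalysed ortho-selective bromination of a phenol; the N-bromoamine formed from NBS is hydrogen-bonded to the hydroxyl and delivers bromine to both ortho carbons, and the para carbon is in addition shielded by two benzyloxy groups.

Step 4
Reactants: 5 3,5-bis(benzyloxy)-2,6-dibromophenol
Product: 6 1,5-bis(benzyloxy)-2,4-dibromo-3-{[2-(trimethylsilyl)ethoxy]methoxy}benzene
Conditions: SEMCl, i-Pr2NEt, CH2Cl2, rt
Reagents that add atoms: 2-(trimethylsilyl)ethoxymethyl chloride, C[Si](C)(C)CCOCCl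
Why: Acetal protection of the acidic dibromophenol; it removes the acidic proton before the organozinc step and uses the same group as on 3, so that one later operation frees all five hydroxyls.

Step 5
Reactants: 3 1-(benzyloxy)-3,5-bis{[2-(trimethylsilyl)ethoxy]methoxy}benzene; 6 1,5-bis(benzyloxy)-2,4-dibromo-3-{[2-(trimethylsilyl)ethoxy]methoxy}benzene
Product: 9 4,4',4'',6'-tetrakis(benzyloxy)-2,2',2'',6,6''-pentakis{[2-(trimethylsilyl)ethoxy]methoxy}-1,1':3',1''-terphenyl, via aryllithium 7 (not isolated), via arylzinc chloride 8 (not isolated)
Conditions: 3 (2.6 equiv), n-BuLi, THF, 0 °C; ZnCl2, 0 °C to rt; then 6, Pd(OAc)2 (cat.), RuPhos, THF, 65 °C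
Reagents that add atoms: n-butyllithium, [Li]CCCC (lithium, in 7 only); zinc chloride, Cl[Zn]Cl (zinc and chlorine, in 8 only)
Why: Directed ortho-metalation between the two acetal oxygens, transmetalation to zinc and two-fold Negishi coupling; a bulky electron-rich dialkylbiarylphosphine on zerovalent palladium is the established catalyst type for tetra-ortho-substituted biaryls, and the arylzinc avoids the protodeboronation of a 2,6-dialkoxyarylboronic acid.

Step 6
Reactants: 9 the penta-acetal tetrabenzyl terphenyl
Product: 10 4,4',4'',6'-tetrakis(benzyloxy)-[1,1':3',1''-terphenyl]-2,2',2'',6,6''-pentol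
Conditions: HCl (1 M in MeOH), THF, 40 °C, Ar
Reagents that add atoms: none
Why: Acid-catalysed acetal solvolysis; methanol in large excess traps the CH2 unit as dimethoxymethane, benzyl ethers are untouched, and the air-sensitive pentaol is used directly under argon.

Step 7
Reactants: 10 the tetrabenzyl pentaol
Product: 12 4,4',4'',6'-tetrakis(benzyloxy)-2',6,6''-trihydroxy-[1,1':3',1''-terphenyl]-2,2''-diyl bis(hydrogen sulfate), via bicyclic triaryl borate 11 (not isolated)
Conditions: B(OMe)3 (1.0 equiv), toluene, 5 Å sieves, 80 °C; then SO3·NMe3 (2.4 equiv), Et3N, MeCN, 40 °C; then H2O, NaHCO3, rt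
Reagents that add atoms: sulfur trioxide–trimethylamine complex, C[N+](C)(C)S(=O)(=O)[O-] (the two SO3 units of 12); trimethyl borate, COB(OC)OC (boron, in 11 only)
Why: Proposed new method: B(OMe)3 should exchange its three methoxy groups for the ring B hydroxyl and for one ortho hydroxyl of ring A and of ring C, each exchange being attack of a phenol oxygen on boron with loss of MeOH (taken up by the sieves), so that two seven-membered 1,3,2-dioxaborepine rings sharing the B–O bond of ring B are closed by B–O bond formation. The closest known reaction types are the seven-membered cyclic borates of 2,2'-biphenols and the boron and tin templates used for site-selective acylation and sulfation of polyols. A bond-length estimate suggests that the cage needs both outer rings tilted to the same face of ring B by roughly 45° with some in-plane bending, so it should be strained but within reach, while the second ortho oxygen of each outer ring is turned toward the benzyloxy side of ring B and cannot bind the same boron. These two hydroxyls are then the only free phenols; each attacks sulfur of SO3·NMe3 with Et3N as proton acceptor to form the aryl O–S bond, and the negative charge of a sulfate discourages further reaction nearby. Aqueous NaHCO3 then hydrolyses the three B–OAr bonds, so both borate rings open again and boron leaves as boric acid. No stereocentre is formed, and delivery of both sulfates to the face away from boron has no lasting stereochemical meaning because the axes are not fixed in 13. The selectivity needed, no sulfate on ring B and one per outer ring, is secured by the substrate itself: only the ring B hydroxyl and its two neighbours can fill the three valences of one boron, and one equivalent of boron is used so that no other hydroxyl is esterified.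

Step 8
Reactants: 12 the tetrabenzyl disulfate (as its sodium salt)
Product: 13 2',4,4',4'',6,6',6''-heptahydroxy-[1,1':3',1''-terphenyl]-2,2''-diyl bis(hydrogen sulfate) (target)
Conditions: H2 (1 atm), Pd/C, MeOH–H2O, rt; then sulfonic acid resin (H+ form), 0 °C, freeze-drying
Reagents that add atoms: none
Why: Hydrogenolysis of benzyl aryl ethers, to which aryl sulfate salts are inert under neutral conditions; the cold resin only exchanges sodium for protons, and the product is best stored as the salt.

## Compound list

1 | phloroglucinol (benzene-1,3,5-triol) | Oc1cc(O)cc(O)c1 | starting material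
2 | 5-(benzyloxy)benzene-1,3-diol | Oc1cc(O)cc(OCc2ccccc2)c1 | intermediate
3 | 1-(benzyloxy)-3,5-bis{[2-(trimethylsilyl)ethoxy]methoxy}benzene | C[Si](C)(C)CCOCOc1cc(OCc2ccccc2)cc(OCOCC[Si](C)(C)C)c1 | intermediate
4 | 3,5-bis(benzyloxy)phenol | Oc1cc(OCc2ccccc2)cc(OCc2ccccc2)c1 | starting material
5 | 3,5-bis(benzyloxy)-2,6-dibromophenol | Oc1c(Br)c(OCc2ccccc2)cc(OCc2ccccc2)c1Br | intermediate
6 | 1,5-bis(benzyloxy)-2,4-dibromo-3-{[2-(trimethylsilyl)ethoxy]methoxy}benzene | C[Si](C)(C)CCOCOc1c(Br)c(OCc2ccccc2)cc(OCc2ccccc2)c1Br | intermediate
7 | [4-(benzyloxy)-2,6-bis{[2-(trimethylsilyl)ethoxy]methoxy}phenyl]lithium (formed in the flask) | [Li]c1c(OCOCC[Si](C)(C)C)cc(OCc2ccccc2)cc1OCOCC[Si](C)(C)C | intermediate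
8 | [4-(benzyloxy)-2,6-bis{[2-(trimethylsilyl)ethoxy]methoxy}phenyl]zinc chloride (formed in the flask) | Cl[Zn]c1c(OCOCC[Si](C)(C)C)cc(OCc2ccccc2)cc1OCOCC[Si](C)(C)C | intermediate
9 | 4,4',4'',6'-tetrakis(benzyloxy)-2,2',2'',6,6''-pentakis{[2-(trimethylsilyl)ethoxy]methoxy}-1,1':3',1''-terphenyl | C[Si](C)(C)CCOCOc1c(-c2c(OCOCC[Si](C)(C)C)cc(OCc3ccccc3)cc2OCOCC[Si](C)(C)C)c(OCc2ccccc2)cc(OCc2ccccc2)c1-c1c(OCOCC[Si](C)(C)C)cc(OCc2ccccc2)cc1OCOCC[Si](C)(C)C | intermediate
10 | 4,4',4'',6'-tetrakis(benzyloxy)-[1,1':3',1''-terphenyl]-2,2',2'',6,6''-pentol | Oc1c(-c2c(O)cc(OCc3ccccc3)cc2O)c(OCc2ccccc2)cc(OCc2ccccc2)c1-c1c(O)cc(OCc2ccccc2)cc1O | intermediate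
11 | bicyclic triaryl borate of 10: boron bound to the ring B oxygen and to one ortho oxygen of ring A and of ring C, the other ortho hydroxyl of each outer ring free (formed in the flask) | B12Oc3cc(OCc4ccccc4)cc(O)c3-c3c(OCc4ccccc4)cc(OCc4ccccc4)c(c3O1)-c1c(O)cc(OCc3ccccc3)cc1O2 | intermediate
12 | 4,4',4'',6'-tetrakis(benzyloxy)-2',6,6''-trihydroxy-[1,1':3',1''-terphenyl]-2,2''-diyl bis(hydrogen sulfate) | O=S(=O)(O)Oc1cc(OCc2ccccc2)cc(O)c1-c1c(OCc2ccccc2)cc(OCc2ccccc2)c(-c2c(O)cc(OCc3ccccc3)cc2OS(=O)(=O)O)c1O | intermediate
13 | 2',4,4',4'',6,6',6''-heptahydroxy-[1,1':3',1''-terphenyl]-2,2''-diyl bis(hydrogen sulfate) | O=S(=O)(O)Oc1cc(O)cc(O)c1-c1c(O)cc(O)c(-c2c(O)cc(O)cc2OS(=O)(=O)O)c1O | target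

## Step count and risks

Total step count: 8. Longest linear sequence: 6 (steps 1, 2, 5, 6, 7, 8; the branch through steps 3 and 4 is equally long).

Step 7 (key step). The second borate ring may fail to close because of strain, or borate groups may exchange between molecules. Either would expose the ring B oxygen or both ortho oxygens of one outer ring to the sulfating agent. The fallback replaces the template by protecting groups; it sets out from 4 and 5 and comes back to the route at 13. 5 is O-benzylated (BnBr, K2CO3, DMF) to 1,3,5-tris(benzyloxy)-2,4-dibromobenzene F1, and 4 is protected with SEMCl and i-Pr2NEt as 1,3-bis(benzyloxy)-5-{[2-(trimethylsilyl)ethoxy]methoxy}benzene F2. n-BuLi metalates F2 at a carbon between the acetal oxygen and a benzyloxy group to [2,4-bis(benzyloxy)-6-{[2-(trimethylsilyl)ethoxy]methoxy}phenyl]lithium F3, which ZnCl2 converts into [2,4-bis(benzyloxy)-6-{[2-(trimethylsilyl)ethoxy]methoxy}phenyl]zinc chloride F4. Negishi coupling of F4 with F1 under the conditions of step 5 should give 2',4,4',4'',6,6',6''-heptakis(benzyloxy)-2,2''-bis{[2-(trimethylsilyl)ethoxy]methoxy}-1,1':3',1''-terphenyl F5. Acidic methanolysis as in step 6 then frees exactly one hydroxyl per outer ring, giving 2',4,4',4'',6,6',6''-heptakis(benzyloxy)-[1,1':3',1''-terphenyl]-2,2''-diol F6. SO3·NMe3 and Et3N sulfate both hydroxyls to 2',4,4',4'',6,6',6''-heptakis(benzyloxy)-[1,1':3',1''-terphenyl]-2,2''-diyl bis(hydrogen sulfate) F7, and hydrogenolysis as in step 8 leads to 13.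

Step 5. The second oxidative addition and transmetalation at the crowded, electron-rich bromide may stall, giving mono-coupling and reductive loss of bromine. The fallback forms the same two bonds by ligand coupling on tetravalent lead; it sets out from 3 and 4, comes back to the route at 10 and makes steps 3 and 4 unnecessary. 3 is lithiated as in step 5 to 7, which is quenched with B(OMe)3 and hydrolysed gently to [4-(benzyloxy)-2,6-bis{[2-(trimethylsilyl)ethoxy]methoxy}phenyl]boronic acid F8. Pb(OAc)4 with catalytic Hg(OAc)2 in CHCl3 converts F8 into [4-(benzyloxy)-2,6-bis{[2-(trimethylsilyl)ethoxy]methoxy}phenyl]lead triacetate F9. F9 (2.5 equiv) with 4 and pyridine should arylate both carbons ortho to the free hydroxyl (Pinhey arylation), giving 3,5-bis(benzyloxy)-2,6-bis[4-(benzyloxy)-2,6-bis{[2-(trimethylsilyl)ethoxy]methoxy}phenyl]phenol F10. The conditions of step 6 convert F10 into 10. This path is held back only because of the toxicity of lead and mercury.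

Step 3. Bromination may also occur at the equally activated para carbon, or go on to the tribromide, because the hydrogen-bond delivery has to outrun the background reaction. The fallback fixes the regiochemistry by construction; it uses commercial 4,6-dibromobenzene-1,3-diol F11 in place of 4 and comes back to the route at 5. Double benzylation (BnBr, K2CO3, DMF) gives 1,5-bis(benzyloxy)-2,4-dibromobenzene F12. LiN(i-Pr)2 in THF at −78 °C removes the proton between the two bromines, giving [3,5-bis(benzyloxy)-2,6-dibromophenyl]lithium F13, which B(OMe)3 traps as dimethyl [3,5-bis(benzyloxy)-2,6-dibromophenyl]boronate F14. Oxidation of F14 with H2O2 and NaOH gives 5.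

Step 6. The alkoxymethyl cations released may be captured by the electron-rich ring carbons, and acid may induce cyclodehydration between neighbouring hydroxyls to dibenzofurans. The fallback changes the cleavage mechanism from acid solvolysis to fluoride-triggered fragmentation at silicon. It sets out from 9 (Bu4NF, ethylenediamine as formaldehyde scavenger, THF, 60 °C, then aqueous NH4Cl) and comes back at 10 without any new compound.

## Further compounds

F1 | step 7 | 1,3,5-tris(benzyloxy)-2,4-dibromobenzene | Brc1c(OCc2ccccc2)cc(OCc2ccccc2)c(Br)c1OCc1ccccc1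
F2 | step 7 | 1,3-bis(benzyloxy)-5-{[2-(trimethylsilyl)ethoxy]methoxy}benzene | C[Si](C)(C)CCOCOc1cc(OCc2ccccc2)cc(OCc2ccccc2)c1
F3 | step 7 | [2,4-bis(benzyloxy)-6-{[2-(trimethylsilyl)ethoxy]methoxy}phenyl]lithium | [Li]c1c(OCOCC[Si](C)(C)C)cc(OCc2ccccc2)cc1OCc1ccccc1
F4 | step 7 | [2,4-bis(benzyloxy)-6-{[2-(trimethylsilyl)ethoxy]methoxy}phenyl]zinc chloride | Cl[Zn]c1c(OCOCC[Si](C)(C)C)cc(OCc2ccccc2)cc1OCc1ccccc1
F5 | step 7 | 2',4,4',4'',6,6',6''-heptakis(benzyloxy)-2,2''-bis{[2-(trimethylsilyl)ethoxy]methoxy}-1,1':3',1''-terphenyl | C[Si](C)(C)CCOCOc1cc(OCc2ccccc2)cc(OCc2ccccc2)c1-c1c(OCc2ccccc2)cc(OCc2ccccc2)c(-c2c(OCOCC[Si](C)(C)C)cc(OCc3ccccc3)cc2OCc2ccccc2)c1OCc1ccccc1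
F6 | step 7 | 2',4,4',4'',6,6',6''-heptakis(benzyloxy)-[1,1':3',1''-terphenyl]-2,2''-diol | Oc1cc(OCc2ccccc2)cc(OCc2ccccc2)c1-c1c(OCc2ccccc2)cc(OCc2ccccc2)c(-c2c(O)cc(OCc3ccccc3)cc2OCc2ccccc2)c1OCc1ccccc1
F7 | step 7 | 2',4,4',4'',6,6',6''-heptakis(benzyloxy)-[1,1':3',1''-terphenyl]-2,2''-diyl bis(hydrogen sulfate) | O=S(=O)(O)Oc1cc(OCc2ccccc2)cc(OCc2ccccc2)c1-c1c(OCc2ccccc2)cc(OCc2ccccc2)c(-c2c(OS(=O)(=O)O)cc(OCc3ccccc3)cc2OCc2ccccc2)c1OCc1ccccc1
F8 | step 5 | [4-(benzyloxy)-2,6-bis{[2-(trimethylsilyl)ethoxy]methoxy}phenyl]boronic acid | OB(O)c1c(OCOCC[Si](C)(C)C)cc(OCc2ccccc2)cc1OCOCC[Si](C)(C)C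
F9 | step 5 | [4-(benzyloxy)-2,6-bis{[2-(trimethylsilyl)ethoxy]methoxy}phenyl]lead triacetate | CC(=O)O[Pb](OC(C)=O)(OC(C)=O)c1c(OCOCC[Si](C)(C)C)cc(OCc2ccccc2)cc1OCOCC[Si](C)(C)C
F10 | step 5 | 3,5-bis(benzyloxy)-2,6-bis[4-(benzyloxy)-2,6-bis{[2-(trimethylsilyl)ethoxy]methoxy}phenyl]phenol | Oc1c(-c2c(OCOCC[Si](C)(C)C)cc(OCc3ccccc3)cc2OCOCC[Si](C)(C)C)c(OCc2ccccc2)cc(OCc2ccccc2)c1-c1c(OCOCC[Si](C)(C)C)cc(OCc2ccccc2)cc1OCOCC[Si](C)(C)C
F11 | step 3 | 4,6-dibromobenzene-1,3-diol | Oc1cc(O)c(Br)cc1Br
F12 | step 3 | 1,5-bis(benzyloxy)-2,4-dibromobenzene | Brc1cc(Br)c(OCc2ccccc2)cc1OCc1ccccc1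
F13 | step 3 | [3,5-bis(benzyloxy)-2,6-dibromophenyl]lithium | [Li]c1c(Br)c(OCc2ccccc2)cc(OCc2ccccc2)c1Br
F14 | step 3 | dimethyl [3,5-bis(benzyloxy)-2,6-dibromophenyl]boronate | COB(OC)c1c(Br)c(OCc2ccccc2)cc(OCc2ccccc2)c1Br
F0 | step 6 | none | none
A1 | alternative 1 | terphenyl diol with, on each outer ring, a free ortho hydroxyl, a para pivalate and an ortho benzyl ether; ring B tribenzylated | Oc1cc(OC(=O)C(C)(C)C)cc(OCc2ccccc2)c1-c1c(OCc2ccccc2)cc(OCc2ccccc2)c(-c2c(O)cc(OC(=O)C(C)(C)C)cc2OCc2ccccc2)c1OCc1ccccc1
A2 | alternative 1 | 1,3,5-tris(benzyloxy)benzene carrying at C2 and C4 a 2-(benzyloxy)-3-(pivaloyloxy)pent-1-en-4-yn-1-yl arm (alkene geometry and carbinol configuration unspecified) | C#CC(OC(=O)C(C)(C)C)C(OCc1ccccc1)=Cc1c(OCc2ccccc2)cc(OCc2ccccc2)c(C=C(OCc2ccccc2)C(OC(=O)C(C)(C)C)C#C)c1OCc1ccccc1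
A3 | alternative 2 | terphenyl with ring B bearing a free hydroxyl between the aryl groups, one triisopropylsilyl ether and one benzyl ether; outer rings with ortho methoxymethyl ether, ortho benzyl ether and para benzyl ether | Oc1c(-c2c(OCOC)cc(OCc3ccccc3)cc2OCc2ccccc2)c(OCc2ccccc2)cc(O[Si](C(C)C)(C(C)C)C(C)C)c1-c1c(OCOC)cc(OCc2ccccc2)cc1OCc1ccccc1
A4 | alternative 2 | 3-(benzyloxy)-4-[2,4-bis(benzyloxy)-6-(methoxymethoxy)phenyl]cyclobut-2-en-1-one (racemic) | O=C1C=C(OCc2ccccc2)C1c1c(OCOC)cc(OCc2ccccc2)cc1OCc1ccccc1
A5 | alternative 2 | {[2,4-bis(benzyloxy)-6-(methoxymethoxy)phenyl]ethynyloxy}triisopropylsilane | CC(C)[Si](OC#Cc1c(OCOC)cc(OCc2ccccc2)cc1OCc1ccccc1)(C(C)C)C(C)C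
A6 | alternative 3 | terphenyl diol with, on each outer ring, a free ortho hydroxyl, an ortho triisopropylsilyl ether and a para benzyl ether; ring B tribenzylated | Oc1cc(OCc2ccccc2)cc(O[Si](C(C)C)(C(C)C)C(C)C)c1-c1c(OCc2ccccc2)cc(OCc2ccccc2)c(-c2c(O)cc(OCc3ccccc3)cc2O[Si](C(C)C)(C(C)C)C(C)C)c1OCc1ccccc1
A7 | alternative 3 | 3-(benzyloxy)cyclobut-2-en-1-one | O=C1C=C(OCc2ccccc2)C1
A8 | alternative 3 | 1,3,5-tris(benzyloxy)-2,4-bis{[(triisopropylsilyl)oxy]ethynyl}benzene | CC(C)[Si](OC#Cc1c(OCc2ccccc2)cc(OCc2ccccc2)c(C#CO[Si](C(C)C)(C(C)C)C(C)C)c1OCc1ccccc1)(C(C)C)C(C)C
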